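The route rests on disconnecting the aryl ether bond O1–C8a and closing the pyranone ring onto an aryne. The precursor is an (S)-β-hydroxy ketone whose ring A carries a triflate at C8a and iodine at C8; it comes from resacetophenone, a diprenylated ring B aldehyde and an enantioselective β-borylation of their chalcone. In one operation, iodine–magnesium exchange unmasks the C8a≡C8 aryne, the tethered C2 alkoxide adds to C8a, and the C8–Mg bond left behind is prenylated. The step exploits the vicinal O1/prenyl pair at C8a/C8 of ring A, flanked by the C4a acyl tether and the C7 oxygen, which both steer oxygen to C8a. Enolate hydroxylation then sets C3 trans to the C2 aryl group.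

Key step: step 8

Remark (assumption): flavanone numbering (O1, C2, C3, C4, C4a, C5–C8, C8a) is used throughout. In step 7 the sense of induction is assumed to follow that of simple chalcones, and the ligand antipode that delivers the (S)-carbinol is the one used.

Step 1
Reactants: 1 2,4-dihydroxyacetophenone
Product: 2 1-(2,4-dihydroxy-3-iodophenyl)ethanone
Conditions: I2, HIO3, EtOH/H2O, 35 °C
Reagents that add atoms: iodine, II; iodic acid, OI(=O)=O
Why: Electrophilic aromatic iodination should go to C3, the position ortho to both hydroxyl groups of the chelated ketone (any 5-iodo isomer is removed by crystallisation); no stereocenter is formed.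

Step 2
Reactants: 2 1-(2,4-dihydroxy-3-iodophenyl)ethanone
Product: 3 1-[2-hydroxy-3-iodo-4-(methoxymethoxy)phenyl]ethanone
Conditions: MOMCl (1.1 equiv), K2CO3, acetone, 0 °C to rt
Reagents that add atoms: chloromethyl methyl ether, COCCl
Why: Williamson-type O-alkylation; the 2-hydroxyl is deactivated by its hydrogen bond to the acetyl carbonyl, so only the 4-hydroxyl should be protected.

Step 3
Reactants: 4 4-hydroxybenzaldehyde
Product: 5 4-hydroxy-3,5-bis(3-methylbut-2-enyl)benzaldehyde
Conditions: prenyl bromide (2.5 equiv), KOH (10% aq), rt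
Reagents that add atoms: prenyl bromide (1-bromo-3-methylbut-2-ene), CC(C)=CCBr
Why: Ortho-C-alkylation of the ambident phenoxide in water, where hydrogen bonding to the phenoxide oxygen suppresses O-alkylation, should install prenyl groups at both free ortho positions; mono-C-prenyl and O-prenyl by-products are separated by chromatography.

Step 4
Reactants: 5 4-hydroxy-3,5-bis(3-methylbut-2-enyl)benzaldehyde
Product: 6 4-(methoxymethoxy)-3,5-bis(3-methylbut-2-enyl)benzaldehyde
Conditions: MOMCl, K2CO3, acetone, 50 °C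
Reagents that add atoms: chloromethyl methyl ether, COCCl
Why: Williamson-type O-alkylation of the hindered phenoxide with the reactive chloromethyl ether should give an acetal that survives the later base, Grignard and enolate steps and leaves under mild acid.

Step 5
Reactants: 3 1-[2-hydroxy-3-iodo-4-(methoxymethoxy)phenyl]ethanone; 6 4-(methoxymethoxy)-3,5-bis(3-methylbut-2-enyl)benzaldehyde
Product: 7 (E)-1-[2-hydroxy-3-iodo-4-(methoxymethoxy)phenyl]-3-[4-(methoxymethoxy)-3,5-bis(3-methylbut-2-enyl)phenyl]prop-2-en-1-one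
Conditions: KOH (50% aq), EtOH, rt; cold dilute acid work-up
Reagents that add atoms: none
Why: Claisen–Schmidt aldol condensation; the methyl ketone enolate adds to the non-enolisable aldehyde and E1cB dehydration should give the (E)-enone, the aryl iodide and both acetals being inert to hydroxide.

Step 6
Reactants: 7 (E)-1-[2-hydroxy-3-iodo-4-(methoxymethoxy)phenyl]-3-[4-(methoxymethoxy)-3,5-bis(3-methylbut-2-enyl)phenyl]prop-2-en-1-one
Product: 8 2-iodo-3-(methoxymethoxy)-6-{(E)-3-[4-(methoxymethoxy)-3,5-bis(3-methylbut-2-enyl)phenyl]prop-2-enoyl}phenyl trifluoromethanesulfonate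
Conditions: Tf2O, pyridine, CH2Cl2, −20 to 0 °C
Reagents that add atoms: trifluoromethanesulfonic anhydride, O=S(=O)(OS(=O)(=O)C(F)(F)F)C(F)(F)F
Why: O-sulfonylation of the chelated phenol turns the C8a oxygen of resacetophenone into the leaving group needed for aryne formation and blocks oxa-Michael closure of the chalcone; pyridine buffers the acid so the acetals survive.

Step 7
Reactants: 8 2-iodo-3-(methoxymethoxy)-6-{(E)-3-[4-(methoxymethoxy)-3,5-bis(3-methylbut-2-enyl)phenyl]prop-2-enoyl}phenyl trifluoromethanesulfonate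
Product: 10 2-iodo-3-(methoxymethoxy)-6-{(3S)-3-hydroxy-3-[4-(methoxymethoxy)-3,5-bis(3-methylbut-2-enyl)phenyl]propanoyl}phenyl trifluoromethanesulfonate, via pinacol boronate 9 (not isolated)
Conditions: CuCl (5 mol%), NaOtBu (10 mol%), (R)-1-[(Sp)-2-(diphenylphosphino)ferrocenyl]ethyldicyclohexylphosphine or its antipode (6 mol%), B2pin2, MeOH, THF, 0 °C to rt; then NaBO3·4H2O, THF/H2O, rt
Reagents that add atoms: sodium perborate (NaBO3, monomeric formula), [Na+].[O-]OB=O (hydroxyl oxygen); bis(pinacolato)diboron, CC1(C)OB(OC1(C)C)B1OC(C)(C)C(C)(C)O1 (boryl group of 9 only)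
Why: Enantioselective copper-catalysed conjugate borylation of the enone followed by stereoretentive perborate oxidation of the C–B bond; the chiral bisphosphine–copper boryl complex selects the enone face and so sets the carbinol carbon (later C2) as (S), while the nucleophilic boryl copper should leave the three prenyl alkenes untouched.

Step 8
Reactants: 10 2-iodo-3-(methoxymethoxy)-6-{(3S)-3-hydroxy-3-[4-(methoxymethoxy)-3,5-bis(3-methylbut-2-enyl)phenyl]propanoyl}phenyl trifluoromethanesulfonate
Product: 14 (2S)-7-(methoxymethoxy)-2-[4-(methoxymethoxy)-3,5-bis(3-methylbut-2-enyl)phenyl]-8-(3-methylbut-2-enyl)chroman-4-one, via chloromagnesium alkoxide 11 (not isolated), via aryne 12 (not isolated), via arylmagnesium chloride 13 (not isolated)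
Conditions: MeMgCl (1.0 equiv), THF, −78 °C; i-PrMgCl·LiCl (1.05 equiv), −78 to −40 °C; CuBr·SMe2 (20 mol%), prenyl bromide (1.5 equiv), −40 to 0 °C; aq NH4Cl
Reagents that add atoms: prenyl bromide (1-bromo-3-methylbut-2-ene), CC(C)=CCBr; methylmagnesium chloride, C[Mg]Cl (MgCl of 11 to 13 only)
Why: Deprotonation gives alkoxide 11, iodine–magnesium exchange at C8 with loss of the neighbouring triflate gives the C8a≡C8 aryne 12, the alkoxide oxygen adds to C8a to leave arylmagnesium 13, and copper-catalysed SN2 allylation with prenyl bromide gives 14. The closest known reaction types are the cyclisation of a tethered alkoxide onto an aryne and the allylation of aryne-derived arylmagnesium reagents under monovalent copper catalysis. The pyranone ring closes in a 6-exo-dig mode, the oxygen attacking C8a in the plane of the aryne. No stereocenter is formed, and C2 is carried through because only its O–Mg bond reacts, provided the magnesium aldolate is kept cold so that retro-aldol cleavage does not intervene. Oxygen at C8a and carbon at C8 are secured by the three-atom tether from C4a (attack at C8 would need a meta-bridged ring) and reinforced by the C7 methoxymethoxy group, which makes C8a the electrophilic aryne carbon and chelates the C8–Mg bond; the doubly ortho-substituted arylcopper should attack the unhindered α-carbon of prenyl bromide. Chemoselectivity toward the ketone relies on exchange of the activated iodide at −78 °C being much faster than Grignard addition or enolisation.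

Step 9
Reactants: 14 (2S)-7-(methoxymethoxy)-2-[4-(methoxymethoxy)-3,5-bis(3-methylbut-2-enyl)phenyl]-8-(3-methylbut-2-enyl)chroman-4-one
Product: 16 (2R,3R)-3-hydroxy-7-(methoxymethoxy)-2-[4-(methoxymethoxy)-3,5-bis(3-methylbut-2-enyl)phenyl]-8-(3-methylbut-2-enyl)chroman-4-one, via potassium enolate 15 (not isolated)
Conditions: KN(SiMe3)2 (1.2 equiv), THF, −78 °C; 2-(phenylsulfonyl)-3-phenyloxaziridine, −78 °C; aq NH4Cl
Reagents that add atoms: 2-(phenylsulfonyl)-3-phenyloxaziridine, O=S(=O)(N1OC1c1ccccc1)c1ccccc1; potassium bis(trimethylsilyl)amide, C[Si](C)(C)[N-][Si](C)(C)C.[K+] (potassium of 15 only)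
Why: Davis oxidation of the potassium enolate; the oxaziridine should approach C3 from the face opposite the C2 aryl group, giving the 2,3-trans (2R,3R) ketol, while poor overlap of the endocyclic C2–O1 bond with the enolate π system disfavours ring opening at −78 °C.

Step 10
Reactants: 16 (2R,3R)-3-hydroxy-7-(methoxymethoxy)-2-[4-(methoxymethoxy)-3,5-bis(3-methylbut-2-enyl)phenyl]-8-(3-methylbut-2-enyl)chroman-4-one
Product: 17 (2R,3R)-3,7-dihydroxy-2-[4-hydroxy-3,5-bis(3-methylbut-2-enyl)phenyl]-8-(3-methylbut-2-enyl)chroman-4-one (CNP0316331.1)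
Conditions: HCl (3 M aq), MeOH, 40 °C
Reagents that add atoms: none
Why: Acid-catalysed transacetalisation of both methoxymethyl ethers to methanol; mild acid and moderate temperature should leave the prenyl groups (no chroman formation) and the trans ketol untouched.

Compound list
1 | 2,4-dihydroxyacetophenone | CC(=O)c1ccc(O)cc1O | starting material
2 | 1-(2,4-dihydroxy-3-iodophenyl)ethanone | CC(=O)c1ccc(O)c(I)c1O | intermediate
3 | 1-[2-hydroxy-3-iodo-4-(methoxymethoxy)phenyl]ethanone | CC(=O)c1ccc(OCOC)c(I)c1O | intermediate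
4 | 4-hydroxybenzaldehyde | O=Cc1ccc(O)cc1 | starting material
5 | 4-hydroxy-3,5-bis(3-methylbut-2-enyl)benzaldehyde | CC(C)=CCc1cc(C=O)cc(CC=C(C)C)c1O | intermediate
6 | 4-(methoxymethoxy)-3,5-bis(3-methylbut-2-enyl)benzaldehyde | CC(C)=CCc1cc(C=O)cc(CC=C(C)C)c1OCOC | intermediate
7 | (E)-1-[2-hydroxy-3-iodo-4-(methoxymethoxy)phenyl]-3-[4-(methoxymethoxy)-3,5-bis(3-methylbut-2-enyl)phenyl]prop-2-en-1-one | COCOc1ccc(C(=O)/C=C/c2cc(CC=C(C)C)c(OCOC)c(CC=C(C)C)c2)c(O)c1I | intermediate
8 | 2-iodo-3-(methoxymethoxy)-6-{(E)-3-[4-(methoxymethoxy)-3,5-bis(3-methylbut-2-enyl)phenyl]prop-2-enoyl}phenyl trifluoromethanesulfonate | COCOc1ccc(C(=O)/C=C/c2cc(CC=C(C)C)c(OCOC)c(CC=C(C)C)c2)c(OS(=O)(=O)C(F)(F)F)c1I | intermediate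
9 | (3S)-3-(pinacolboryl) ketone: 2-iodo-3-(methoxymethoxy)-6-{(3S)-3-[4-(methoxymethoxy)-3,5-bis(3-methylbut-2-enyl)phenyl]-3-(4,4,5,5-tetramethyl-1,3,2-dioxaborolan-2-yl)propanoyl}phenyl trifluoromethanesulfonate | COCOc1ccc(C(=O)C[C@H](B3OC(C)(C)C(C)(C)O3)c2cc(CC=C(C)C)c(OCOC)c(CC=C(C)C)c2)c(OS(=O)(=O)C(F)(F)F)c1I | intermediate (not isolated)
10 | 2-iodo-3-(methoxymethoxy)-6-{(3S)-3-hydroxy-3-[4-(methoxymethoxy)-3,5-bis(3-methylbut-2-enyl)phenyl]propanoyl}phenyl trifluoromethanesulfonate | COCOc1ccc(C(=O)C[C@H](O)c2cc(CC=C(C)C)c(OCOC)c(CC=C(C)C)c2)c(OS(=O)(=O)C(F)(F)F)c1I | intermediate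
11 | chloromagnesium (S)-alkoxide of 10 | COCOc1ccc(C(=O)C[C@H](O[Mg]Cl)c2cc(CC=C(C)C)c(OCOC)c(CC=C(C)C)c2)c(OS(=O)(=O)C(F)(F)F)c1I | intermediate (not isolated)
12 | C8a≡C8 aryne carrying the (S)-chloromagnesium alkoxide side chain | COCOC1=CC=C(C(=O)C[C@H](O[Mg]Cl)c2cc(CC=C(C)C)c(OCOC)c(CC=C(C)C)c2)C#C1 | intermediate (not isolated)
13 | (2S)-8-(chloromagnesio)-7-(methoxymethoxy)-2-[4-(methoxymethoxy)-3,5-bis(3-methylbut-2-enyl)phenyl]chroman-4-one | CC(C)=CCc1cc([C@H]2Oc3c(ccc(OCOC)c3[Mg]Cl)C(=O)C2)cc(CC=C(C)C)c1OCOC | intermediate (not isolated)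
14 | (2S)-7-(methoxymethoxy)-2-[4-(methoxymethoxy)-3,5-bis(3-methylbut-2-enyl)phenyl]-8-(3-methylbut-2-enyl)chroman-4-one | CC(C)=CCc1cc([C@H]2Oc3c(ccc(OCOC)c3CC=C(C)C)C(=O)C2)cc(CC=C(C)C)c1OCOC | intermediate
15 | potassium enolate of 14 (2S) | CC(C)=CCc1cc([C@H]2Oc3c(ccc(OCOC)c3CC=C(C)C)C([O-])=C2)cc(CC=C(C)C)c1OCOC.[K+] | intermediate (not isolated)
16 | (2R,3R)-3-hydroxy-7-(methoxymethoxy)-2-[4-(methoxymethoxy)-3,5-bis(3-methylbut-2-enyl)phenyl]-8-(3-methylbut-2-enyl)chroman-4-one | CC(C)=CCc1cc([C@H]2Oc3c(ccc(OCOC)c3CC=C(C)C)C(=O)[C@@H]2O)cc(CC=C(C)C)c1OCOC | intermediate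
17 | (2R,3R)-3,7-dihydroxy-2-[4-hydroxy-3,5-bis(3-methylbut-2-enyl)phenyl]-8-(3-methylbut-2-enyl)chroman-4-one (CNP0316331.1) | CC(C)=CCc1cc([C@H]2Oc3c(ccc(O)c3CC=C(C)C)C(=O)[C@@H]2O)cc(CC=C(C)C)c1O | target

Total step count: 10. Longest linear sequence: 8 steps (steps 1, 2, 5, 6, 7, 8, 9, 10 from compound 1; equally steps 3, 4, 5–10 from compound 4).

Steps most likely to fail

Step 8. The C8–magnesium bond may be protonated before allylation, the magnesium aldolate may undergo retro-aldol cleavage, the Grignard reagent may add to the ketone, or allylation may occur at the γ-carbon of prenyl bromide. The fallback separates the two bond formations. Setting out from 10, a Stille coupling with tributyl(3-methylbut-2-enyl)stannane (Pd(PPh3)4, dioxane, 80 °C, no chloride additive so that the iodide reacts before the triflate) should give 3-(methoxymethoxy)-2-(3-methylbut-2-enyl)-6-{(3S)-3-hydroxy-3-[4-(methoxymethoxy)-3,5-bis(3-methylbut-2-enyl)phenyl]propanoyl}phenyl trifluoromethanesulfonate F1. An intramolecular Buchwald–Hartwig etherification of the aryl triflate (Pd(OAc)2, 2-(di-tert-butylphosphino)-2',4',6'-triisopropylbiphenyl, K3PO4, toluene, 80 °C) would then form the same O1–C8a bond and return to the route at 14.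

Step 7. The copper boryl species may borylate the carbon–iodine bond, and the twisted, doubly ortho-substituted aroyl group may erode facial selectivity. The fallback sets out from 8 with a nucleophilic asymmetric epoxidation of the enone (La(OiPr)3, BINOL antipode chosen for this sense, Ph3As=O, t-BuOOH, 4 Å molecular sieves, THF, rt), which leaves the prenyl alkenes alone and should give the trans epoxy ketone [(2S,3R)-3-[4-(methoxymethoxy)-3,5-bis(3-methylbut-2-enyl)phenyl]oxiran-2-yl] aryl ketone F2. Reductive cleavage of the Cα–O bond with phenylselenide ((PhSe)2, NaBH4, AcOH, EtOH, 0 °C) keeps the benzylic C–O stereocenter and returns to the route at 10.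

Step 9. The enolate may open by β-elimination of the ring A aryloxide (loss of C2 configuration), or the product alkoxide may add to the sulfonimine by-product. The fallback avoids a strongly basic enolate. Setting out from 14, soft enolisation (Me3SiOTf, Et3N, CH2Cl2, 0 °C) should give the (2S)-4-(trimethylsilyloxy)-2H-chromene F3. An O-selective nitroso aldol reaction with nitrosobenzene (Et3SiOTf cat., CH2Cl2, −78 °C), anti to the C2 aryl group, should give the (2R,3R)-3-(anilinooxy)chroman-4-one F4. Cleavage of the N–O bond (CuSO4 cat., MeOH, rt) returns to the route at 16.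

Further compounds
F1 | step 8 | 3-(methoxymethoxy)-2-(3-methylbut-2-enyl)-6-{(3S)-3-hydroxy-3-[4-(methoxymethoxy)-3,5-bis(3-methylbut-2-enyl)phenyl]propanoyl}phenyl trifluoromethanesulfonate | COCOc1ccc(C(=O)C[C@H](O)c2cc(CC=C(C)C)c(OCOC)c(CC=C(C)C)c2)c(OS(=O)(=O)C(F)(F)F)c1CC=C(C)C
F2 | step 7 | 2-iodo-3-(methoxymethoxy)-6-{(2S,3R)-3-[4-(methoxymethoxy)-3,5-bis(3-methylbut-2-enyl)phenyl]oxirane-2-carbonyl}phenyl trifluoromethanesulfonate | COCOc1ccc(C(=O)[C@H]2O[C@@H]2c3cc(CC=C(C)C)c(OCOC)c(CC=C(C)C)c3)c(OS(=O)(=O)C(F)(F)F)c1I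
F3 | step 9 | (2S)-7-(methoxymethoxy)-2-[4-(methoxymethoxy)-3,5-bis(3-methylbut-2-enyl)phenyl]-8-(3-methylbut-2-enyl)-4-(trimethylsilyloxy)-2H-chromene | CC(C)=CCc1cc([C@H]2Oc3c(ccc(OCOC)c3CC=C(C)C)C(O[Si](C)(C)C)=C2)cc(CC=C(C)C)c1OCOC
F4 | step 9 | (2R,3R)-3-(anilinooxy)-7-(methoxymethoxy)-2-[4-(methoxymethoxy)-3,5-bis(3-methylbut-2-enyl)phenyl]-8-(3-methylbut-2-enyl)chroman-4-one | CC(C)=CCc1cc([C@H]2Oc3c(ccc(OCOC)c3CC=C(C)C)C(=O)[C@@H]2ONc4ccccc4)cc(CC=C(C)C)c1OCOC
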